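**Strategy.** The target is cut at C11–C12 and C11′–C12′. The two cyclohexane rings are joined only by the C12–C12′ ethano bridge, and each ring carbon C11 lies between quaternary C6 and the C10 carbinol, so a two-carbon linchpin can be added to C11 ketones. Acetylene, metallated twice, adds to the C11 carbonyl of two molecules of one enantiopure ring-A ketone (C7–O and C3–O as TBS ethers, made from (S)-Wieland–Miescher ketone), forming both skeletal bonds in one operation. The alkyne then forces dehydration into the ring so that oxygen can be moved to C10. The two C10 centres are set by complementary methods and the oxepanes are closed last.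

Key step: step 6

**Remarks on the chemistry (assumptions)**
- Numbering per half: O1, C2 (CMe2), C3 (C=O), C4, C5, C6 (CH3), C7 in the oxepane; C6–C11 in the cyclohexane; C12 in the bridge; primes for the second half. β is the face of the C6 methyl.
- The target is not C2-symmetric. C6, C7, C11 are S in both halves, but C10 is R (acetoxy axial, syn to C6–CH3) and C10′ is S (acetoxy equatorial). The route therefore desymmetrises a C2-symmetric diketone by a statistical mono-addition.
- Ketone 6 and diol 9 were checked against the target: C6–CH3 and C7–O are cis and the C5 chain is trans to C7–O, as required. To make this relationship substrate-controlled, 6 is prepared from (S)-Wieland–Miescher ketone, taken as commercially available.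
- Centres that are later erased (epoxide carbons in 11, C11 in 12/13, C3 carbinols in 21–24, C2 in 23) are drawn without configuration.

**Route**

Step 1
Reactants: 1 (S)-Wieland–Miescher ketone
Product: 2 (4aS,5S)-5-hydroxy-4a-methyl-4,4a,5,6,7,8-hexahydronaphthalen-2(3H)-one
Conditions: NaBH4 (0.3 equiv), EtOH, −10 °C
Reagents that add atoms: none
Why: Chemoselective borohydride reduction of the saturated ketone over the less electrophilic enone; hydride should attack anti to the angular methyl, so the new C–O bond (future C7–O) is cis to CH3 (5S).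

Step 2
Reactants: 2 hydroxy enone
Product: 3 (4aS,5S)-5-(tert-butyldimethylsilyloxy)-4a-methyl-4,4a,5,6,7,8-hexahydronaphthalen-2(3H)-one
Conditions: TBSCl, imidazole, DMF, 40 °C
Reagents that add atoms: tert-butyldimethylsilyl chloride, C[Si](C)(Cl)C(C)(C)C
Why: Standard silyl ether formation on the secondary alcohol; no stereocentre is touched.

Step 3
Reactants: 3 silyloxy enone
Product: 4 3-[(1R,2S)-2-(tert-butyldimethylsilyloxy)-1-methyl-6-oxocyclohexyl]propanoic acid
Conditions: RuCl3·xH2O (cat.), NaIO4, MeCN/EtOAc/H2O, 0 °C → rt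
Reagents that add atoms: sodium periodate, [Na+].[O-]I(=O)(=O)=O; water, O
Why: RuO4/periodate oxidative cleavage of the enone C=C should leave the ring ketone (future C11=O) and degrade the α-keto acid by one carbon to the propanoic acid (future C5–C4–C3), the classical enone-to-seco-keto-acid degradation.

Step 4
Reactants: 4 keto acid
Product: 5 (2R,3S)-3-(tert-butyldimethylsilyloxy)-2-(3-hydroxypropyl)-2-methylcyclohexan-1-one
Conditions: BH3·THF (1.1 equiv), THF, −20 → 0 °C
Reagents that add atoms: none
Why: Chemoselective borane reduction; the acid reacts through its acyloxyborane much faster than the ketone, which is additionally shielded by quaternary C6.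

Step 5
Reactants: 5 keto alcohol
Product: 6 (2R,3S)-3-(tert-butyldimethylsilyloxy)-2-methyl-2-[3-(tert-butyldimethylsilyloxy)propyl]cyclohexan-1-one
Conditions: TBSCl, imidazole, DMF, rt
Reagents that add atoms: tert-butyldimethylsilyl chloride, C[Si](C)(Cl)C(C)(C)C
Why: Silylation of the primary alcohol, which also removes any hemiketal equilibrium with the ketone.

Step 6
Reactants: 6 ring-A ketone (two molecules); 7 acetylene
Product: 9 bis-propargylic diol, via ethynyl carbinol 8 (not isolated)
Conditions: 7, n-BuLi (1 equiv), THF, −78 °C, then 6 (1 equiv); n-BuLi (1 equiv), −78 → −20 °C; CeCl3, 6 (1 equiv), −78 °C → rt; aq NH4Cl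
Reagents that add atoms: none
Why: Lithium acetylide adds 1,2 to the C11 carbonyl of one ketone, the terminal alkyne of the resulting alkoxide is metallated again and adds to a second ketone, forming C11–C12 and C11′–C12′. The closest known reaction is the double ethynylation of ketones with acetylene to but-2-yne-1,4-diols (Iotsitch/Favorskii type, here with cerium assistance). No ring is closed. The new carbinol centres C11 and C11′ should arise by axial attack anti to the axial C6 methyl, but they are destroyed in step 7, so their configuration is not needed. The step needs chemoselective 1,2-addition over enolisation and a complete second addition: C6 is quaternary, so only C10 can enolise, and the weakly basic acetylide with CeCl3 activation should suppress that. The silyl ethers are inert, and the β-silyloxy group cannot eliminate because C6 bears no hydrogen.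

Step 7
Reactants: 9 bis-propargylic diol
Product: 10 bis-enyne (C10=C11–C≡C–C11′=C10′)
Conditions: POCl3, pyridine, 70 °C
Reagents that add atoms: none
Why: Dichlorophosphate elimination of tertiary propargylic alcohols (POCl3/pyridine dehydration); only C10–H can be lost because C6 is quaternary and C12 is sp-hybridised, so both alkenes form in the ring.

Step 8
Reactants: 10 bis-enyne
Product: 11 bis-epoxide (C10–C11 and C10′–C11′ oxiranes)
Conditions: mCPBA, NaHCO3, CH2Cl2, 0 °C
Reagents that add atoms: 3-chloroperoxybenzoic acid, OOC(=O)c1cccc(Cl)c1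
Why: Prilezhaev epoxidation of the trisubstituted alkenes, which react far faster than the alkyne; the epoxide configuration is irrelevant because it is erased in step 9.

Step 9
Reactants: 11 bis-epoxide
Product: 12 bis(α-alkynyl ketone) with C10 and C10′ carbonyls
Conditions: BF3·OEt2 (0.2 equiv), CH2Cl2, −78 °C; rapid neutral work-up
Reagents that add atoms: none
Why: Meinwald rearrangement; the Lewis acid opens each oxirane at the tertiary propargylic carbon C11 and a 1,2-hydride shift from C10 should give the C10 ketone with C11–H.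

Step 10
Reactants: 12 bis(α-alkynyl ketone)
Product: 14 C2-symmetric diketone with equatorial bridge at C11 and C11′, via C11-epimeric diketone mixture 13 (not isolated)
Conditions: H2 (1 atm), 10% Pd/C, EtOAc, rt; then K2CO3, MeOH, rt
Reagents that add atoms: none
Why: Heterogeneous hydrogenation saturates the alkyne (and any allenone isomer) to the C12–C12′ ethano bridge, and base-mediated enolisation toward C11 then equilibrates each C11 to the thermodynamically preferred equatorial bridge (C11–H axial, S).

Step 11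
Reactants: 14 C2-symmetric diketone
Product: 15 hydroxy ketone (C10 tertiary alcohol R, C10′ ketone)
Conditions: MeMgBr (1.0 equiv), LaCl3·2LiCl (0.3 equiv), THF, −78 °C
Reagents that add atoms: methylmagnesium bromide, C[Mg]Br
Why: Grignard 1,2-addition with lanthanum assistance against enolisation; the axial trajectory is blocked by the syn-axial C6 methyl, so methyl should enter equatorially from the α face and leave the C10 hydroxyl axial. One equivalent can give at best a statistical share of mono-adduct, which is separable by polarity, and recovered 14 is recycled.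

Step 12
Reactants: 15 hydroxy ketone
Product: 16 methylene alcohol (C10′=CH2)
Conditions: Ph3PCH3Br, KOt-Bu, toluene, 90 °C
Reagents that add atoms: methyltriphenylphosphonium bromide, C[P+](c1ccccc1)(c1ccccc1)c1ccccc1.[Br-]
Why: Wittig methylenation of the hindered ketone with excess salt-free ylide; C11′ already has its thermodynamic configuration and the tertiary alcohol is carried as its alkoxide.

Step 13
Reactants: 16 methylene alcohol
Product: 17 spiro-epoxide (C10′ oxygen equatorial, α)
Conditions: mCPBA, NaHCO3, CH2Cl2, 0 °C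
Reagents that add atoms: 3-chloroperoxybenzoic acid, OOC(=O)c1cccc(Cl)c1
Why: Prilezhaev epoxidation of the exocyclic alkene from the α face, away from the syn-axial C6′ methyl, should place oxygen equatorial and CH2 axial at C10′.

Step 14
Reactants: 17 spiro-epoxide
Product: 18 bis-tertiary diol (C10 R with axial OH, C10′ S with equatorial OH)
Conditions: LiEt3BH, THF, 0 °C → rt
Reagents that add atoms: none
Why: SN2 hydride opening of the 1,1-disubstituted epoxide at its CH2 carbon turns that carbon into the axial methyl and keeps the equatorial C10′–O bond; silyl ethers tolerate Super-Hydride.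

Step 15
Reactants: 18 bis-tertiary diol
Product: 19 tetraol with free C3 and C3′ primary alcohols (C7, C7′ still TBS ethers)
Conditions: CSA (cat.), MeOH/CH2Cl2, 0 °C
Reagents that add atoms: none
Why: Acid-catalysed methanolysis of silyl ethers, selective for the unhindered primary TBS groups over the neopentyl secondary ones.

Step 16
Reactants: 19 tetraol
Product: 20 dialdehyde (C3 and C3′ CHO)
Conditions: Dess–Martin periodinane, NaHCO3, CH2Cl2, 0 °C → rt
Reagents that add atoms: none
Why: Dess–Martin oxidation of the primary alcohols; the tertiary alcohols cannot be oxidised and C7–O is still protected, so no lactol can form.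

Step 17
Reactants: 20 dialdehyde
Product: 21 bis(isopropenyl carbinol) (C3, C3′ epimer mixture)
Conditions: isopropenylmagnesium bromide (excess), THF, −78 → 0 °C
Reagents that add atoms: isopropenylmagnesium bromide, CC(=C)[Mg]Br
Why: Grignard addition to the aldehydes introduces C2 with one methyl and the CH2 that becomes the second methyl; the C3 configuration is irrelevant because C3 ends as a ketone.

Step 18
Reactants: 21 bis(isopropenyl carbinol)
Product: 22 hexaol with free C7 and C7′ hydroxyls
Conditions: TBAF, THF, 60 °C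
Reagents that add atoms: none
Why: Fluoride desilylation of the hindered secondary TBS ethers under non-acidic conditions that spare the allylic and tertiary alcohols.

Step 19
Reactants: 22 hexaol
Product: 24 bis-oxepane tetraol (C3, C3′ carbinols; C10, C10′ tertiary alcohols), via bis-organomercurial 23 (not isolated)
Conditions: Hg(OCOCF3)2, CH2Cl2, 0 °C → rt; then NaBH4, aq NaOH, 0 °C
Reagents that add atoms: none
Why: Intramolecular alkoxymercuration–demercuration; C7–OH should attack the tertiary carbon C2 of the activated 1,1-disubstituted alkene in the 7-exo-trig Markovnikov sense (the only ring alternative is 8-endo), and borohydride replaces Hg by H to complete the gem-dimethyl group. The trans ring fusion is already fixed by C6 and C7.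

Step 20
Reactants: 24 bis-oxepane tetraol
Product: 25 bis-oxepanone diol (C3, C3′ ketones)
Conditions: Dess–Martin periodinane, NaHCO3, CH2Cl2, rt
Reagents that add atoms: none
Why: Dess–Martin oxidation of the two secondary alcohols removes the C3 epimer mixtures; the tertiary alcohols are inert.

Step 21
Reactants: 25 bis-oxepanone diol
Product: 26 target diacetate
Conditions: Ac2O, Sc(OTf)3 (cat.), MeCN, −20 °C
Reagents that add atoms: acetic anhydride, CC(=O)OC(C)=O
Why: Scandium triflate-catalysed acylation is suited to hindered tertiary alcohols (including the axial C10–OH) at a temperature low enough to avoid elimination or enol acetate formation at C4.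

**Compound list**

1 | (S)-Wieland–Miescher ketone, (S)-8a-methyl-3,4,8,8a-tetrahydronaphthalene-1,6(2H,7H)-dione | C[C@]12CCC(=O)C=C1CCCC2=O | starting material
2 | (4aS,5S)-5-hydroxy-4a-methyl-4,4a,5,6,7,8-hexahydronaphthalen-2(3H)-one (OH cis to CH3) | C[C@]12CCC(=O)C=C1CCC[C@@H]2O | intermediate
3 | (4aS,5S)-5-(tert-butyldimethylsilyloxy)-4a-methyl-4,4a,5,6,7,8-hexahydronaphthalen-2(3H)-one | C[C@]12CCC(=O)C=C1CCC[C@@H]2O[Si](C)(C)C(C)(C)C | intermediate
4 | 3-[(1R,2S)-2-(tert-butyldimethylsilyloxy)-1-methyl-6-oxocyclohexyl]propanoic acid | O=C1CCC[C@H](O[Si](C)(C)C(C)(C)C)[C@@]1(C)CCC(=O)O | intermediate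
5 | (2R,3S)-3-(tert-butyldimethylsilyloxy)-2-(3-hydroxypropyl)-2-methylcyclohexan-1-one | O=C1CCC[C@H](O[Si](C)(C)C(C)(C)C)[C@@]1(C)CCCO | intermediate
6 | ring-A ketone, (2R,3S)-3-(tert-butyldimethylsilyloxy)-2-methyl-2-[3-(tert-butyldimethylsilyloxy)propyl]cyclohexan-1-one | O=C1CCC[C@H](O[Si](C)(C)C(C)(C)C)[C@@]1(C)CCCO[Si](C)(C)C(C)(C)C | intermediate
7 | acetylene | C#C | starting material
8 | ethynyl carbinol: 1-ethynyl adduct of 6 at C11 (OH equatorial, drawn for axial attack) | O[C@]1(C#C)CCC[C@H](O[Si](C)(C)C(C)(C)C)[C@@]1(C)CCCO[Si](C)(C)C(C)(C)C | intermediate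
9 | bis-propargylic diol: ethyne-1,2-diyl bridging two C11 carbinols, each ring carrying C6–CH3, C6–(CH2)3OTBS and C7–OTBS | O[C@]1(C#C[C@@]2(O)CCC[C@H](O[Si](C)(C)C(C)(C)C)[C@@]2(C)CCCO[Si](C)(C)C(C)(C)C)CCC[C@H](O[Si](C)(C)C(C)(C)C)[C@@]1(C)CCCO[Si](C)(C)C(C)(C)C | intermediate
10 | bis-enyne: 1,2-bis(cyclohex-1-enyl)ethyne with C10=C11 and C10′=C11′ | C(#CC1=CCC[C@H](O[Si](C)(C)C(C)(C)C)[C@@]1(C)CCCO[Si](C)(C)C(C)(C)C)C1=CCC[C@H](O[Si](C)(C)C(C)(C)C)[C@@]1(C)CCCO[Si](C)(C)C(C)(C)C | intermediate
11 | bis-epoxide: C10–C11 and C10′–C11′ oxiranes on the alkyne (diastereomer mixture) | C(#CC12OC1CC[C@H](O[Si](C)(C)C(C)(C)C)[C@@]2(C)CCCO[Si](C)(C)C(C)(C)C)C12OC1CC[C@H](O[Si](C)(C)C(C)(C)C)[C@@]2(C)CCCO[Si](C)(C)C(C)(C)C | intermediate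
12 | bis(α-alkynyl ketone): C10 and C10′ ketones, C11–C≡C–C11′ | C(#CC1C(=O)CC[C@H](O[Si](C)(C)C(C)(C)C)[C@@]1(C)CCCO[Si](C)(C)C(C)(C)C)C1C(=O)CC[C@H](O[Si](C)(C)C(C)(C)C)[C@@]1(C)CCCO[Si](C)(C)C(C)(C)C | intermediate
13 | saturated diketone with ethano bridge, C11/C11′ epimer mixture | C(CC1C(=O)CC[C@H](O[Si](C)(C)C(C)(C)C)[C@@]1(C)CCCO[Si](C)(C)C(C)(C)C)C1C(=O)CC[C@H](O[Si](C)(C)C(C)(C)C)[C@@]1(C)CCCO[Si](C)(C)C(C)(C)C | intermediate
14 | C2-symmetric diketone: C10 and C10′ ketones, bridge equatorial at C11 and C11′ (both S) | O=C1CC[C@H](O[Si](C)(C)C(C)(C)C)[C@@](C)(CCCO[Si](C)(C)C(C)(C)C)[C@@H]1CC[C@H]1[C@](C)(CCCO[Si](C)(C)C(C)(C)C)[C@@H](O[Si](C)(C)C(C)(C)C)CCC1=O | intermediate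
15 | hydroxy ketone: C10 tertiary alcohol (R, OH axial, CH3 equatorial), C10′ ketone | O[C@]1(C)CC[C@H](O[Si](C)(C)C(C)(C)C)[C@@](C)(CCCO[Si](C)(C)C(C)(C)C)[C@@H]1CC[C@H]1[C@](C)(CCCO[Si](C)(C)C(C)(C)C)[C@@H](O[Si](C)(C)C(C)(C)C)CCC1=O | intermediate
16 | methylene alcohol: C10 carbinol as in 15, C10′=CH2 | O[C@]1(C)CC[C@H](O[Si](C)(C)C(C)(C)C)[C@@](C)(CCCO[Si](C)(C)C(C)(C)C)[C@@H]1CC[C@H]1[C@](C)(CCCO[Si](C)(C)C(C)(C)C)[C@@H](O[Si](C)(C)C(C)(C)C)CCC1=C | intermediate
17 | spiro-epoxide: C10′ oxirane with oxygen equatorial (α) and CH2 axial | O[C@]1(C)CC[C@H](O[Si](C)(C)C(C)(C)C)[C@@](C)(CCCO[Si](C)(C)C(C)(C)C)[C@@H]1CC[C@H]1[C@](C)(CCCO[Si](C)(C)C(C)(C)C)[C@@H](O[Si](C)(C)C(C)(C)C)CC[C@@]12CO2 | intermediate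
18 | bis-tertiary diol: C10 (R, OH axial), C10′ (S, OH equatorial), four TBS ethers | O[C@]1(C)CC[C@H](O[Si](C)(C)C(C)(C)C)[C@@](C)(CCCO[Si](C)(C)C(C)(C)C)[C@@H]1CC[C@H]1[C@](C)(CCCO[Si](C)(C)C(C)(C)C)[C@@H](O[Si](C)(C)C(C)(C)C)CC[C@]1(C)O | intermediate
19 | tetraol: free C3 and C3′ primary alcohols, C7 and C7′ TBS ethers | O[C@]1(C)CC[C@H](O[Si](C)(C)C(C)(C)C)[C@@](C)(CCCO)[C@@H]1CC[C@H]1[C@](C)(CCCO)[C@@H](O[Si](C)(C)C(C)(C)C)CC[C@]1(C)O | intermediate
20 | dialdehyde: C3 and C3′ CHO | O[C@]1(C)CC[C@H](O[Si](C)(C)C(C)(C)C)[C@@](C)(CCC=O)[C@@H]1CC[C@H]1[C@](C)(CCC=O)[C@@H](O[Si](C)(C)C(C)(C)C)CC[C@]1(C)O | intermediate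
21 | bis(isopropenyl carbinol): C3 and C3′ CH(OH)C(CH3)=CH2 (epimers) | O[C@]1(C)CC[C@H](O[Si](C)(C)C(C)(C)C)[C@@](C)(CCC(O)C(C)=C)[C@@H]1CC[C@H]1[C@](C)(CCC(O)C(C)=C)[C@@H](O[Si](C)(C)C(C)(C)C)CC[C@]1(C)O | intermediate
22 | hexaol: free C7, C7′, C3, C3′, C10, C10′ hydroxyls | O[C@]1(C)CC[C@H](O)[C@@](C)(CCC(O)C(C)=C)[C@@H]1CC[C@H]1[C@](C)(CCC(O)C(C)=C)[C@@H](O)CC[C@]1(C)O | intermediate
23 | bis-organomercurial: both oxepanes closed, each C2 bearing CH3 and CH2HgOCOCF3 | O[C@]1(C)CC[C@@H]2OC(C)(C[Hg]OC(=O)C(F)(F)F)C(O)CC[C@@]2(C)[C@@H]1CC[C@H]1[C@]2(C)CCC(O)C(C)(C[Hg]OC(=O)C(F)(F)F)O[C@H]2CC[C@]1(C)O | intermediate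
24 | bis-oxepane tetraol: trans-fused 2,2-dimethyloxepan-3-ols, C10 and C10′ tertiary alcohols | O[C@]1(C)CC[C@@H]2OC(C)(C)C(O)CC[C@@]2(C)[C@@H]1CC[C@H]1[C@]2(C)CCC(O)C(C)(C)O[C@H]2CC[C@]1(C)O | intermediate
25 | bis-oxepanone diol: C3 and C3′ ketones, C10 (R) and C10′ (S) tertiary alcohols | O[C@]1(C)CC[C@@H]2OC(C)(C)C(=O)CC[C@@]2(C)[C@@H]1CC[C@H]1[C@]2(C)CCC(=O)C(C)(C)O[C@H]2CC[C@]1(C)O | intermediate
26 | CNP0325605.1, the C10,C10′-diacetate | CC(=O)O[C@]1(C)CC[C@@H]2OC(C)(C)C(=O)CC[C@@]2(C)[C@@H]1CC[C@H]1[C@]2(C)CCC(=O)C(C)(C)O[C@H]2CC[C@]1(C)OC(C)=O | target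

**Totals.** 21 steps; longest linear sequence 21 steps (from 1; acetylene 7 enters in step 6, where 6 is used twice).

**Steps most likely to fail, with fallbacks**

1. Step 6 (key step). The second addition may stall: the alkoxide-bearing acetylide is aggregated and hindered, so enolisation of the second ketone toward C10 or recovery of mono-adduct can compete. Fallback, from 6 and 7, back at 10: ethynyl carbinol 8 is isolated after the first addition and dehydrated with POCl3/pyridine to terminal enyne F1. F1 is lithiated with n-BuLi and added with CeCl3 to a second equivalent of 6 to give enynol F2, whose dehydration under the same conditions gives bis-enyne 10. The same two bonds are formed, but the second nucleophile no longer carries an alkoxide.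

2. Step 9. The C11 cation may rearrange by ring contraction (C9 migration) instead of hydride shift, or the β,γ-ynone may isomerise and decompose under the Lewis acid. Fallback, from 10 (replacing steps 8–9), back at 14: the two ring alkenes are dihydroxylated with catalytic OsO4/NMO to alkyne tetraol F3, and the alkyne is hydrogenated over Pd/C to saturated tetraol F4. The secondary C10 alcohols are oxidised with Dess–Martin periodinane to bis(α-ketol) F5, and SmI2 in THF/MeOH removes the tertiary C11 hydroxyls reductively to give the epimer mixture 13, which the K2CO3/MeOH equilibration of step 10 converts to 14. No carbocation is involved.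

3. Step 19. Seven-membered ring closure may be slow, so that reversible capture of the mercurinium ion by trifluoroacetate, or reversion to alkene during reduction, competes on a substrate with six free hydroxyls. Fallback, from 22, back at 24: phenylselenoetherification with N-(phenylseleno)phthalimide and catalytic CSA in CH2Cl2 closes both rings irreversibly to the isolable bis(phenylselenomethyl) oxepane F6. Radical reduction with Bu3SnH/AIBN in toluene at 80 °C then converts each CH2SePh into the second C2 methyl, giving 24.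

**Further compounds**

F1 | step 6 | terminal enyne, 1-ethynylcyclohexene from dehydration of 8 | C#CC1=CCC[C@H](O[Si](C)(C)C(C)(C)C)[C@@]1(C)CCCO[Si](C)(C)C(C)(C)C
F2 | step 6 | enynol, adduct of lithiated F1 with 6 | O[C@]1(C#CC2=CCC[C@H](O[Si](C)(C)C(C)(C)C)[C@@]2(C)CCCO[Si](C)(C)C(C)(C)C)CCC[C@H](O[Si](C)(C)C(C)(C)C)[C@@]1(C)CCCO[Si](C)(C)C(C)(C)C
F3 | step 9 | alkyne tetraol, C10/C11 and C10′/C11′ diols | C(#CC1(O)C(O)CC[C@H](O[Si](C)(C)C(C)(C)C)[C@@]1(C)CCCO[Si](C)(C)C(C)(C)C)C1(O)C(O)CC[C@H](O[Si](C)(C)C(C)(C)C)[C@@]1(C)CCCO[Si](C)(C)C(C)(C)C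
F4 | step 9 | saturated tetraol with ethano bridge | C(CC1(O)C(O)CC[C@H](O[Si](C)(C)C(C)(C)C)[C@@]1(C)CCCO[Si](C)(C)C(C)(C)C)C1(O)C(O)CC[C@H](O[Si](C)(C)C(C)(C)C)[C@@]1(C)CCCO[Si](C)(C)C(C)(C)C
F5 | step 9 | bis(α-ketol), C10/C10′ ketones with C11/C11′ tertiary hydroxyls | C(CC1(O)C(=O)CC[C@H](O[Si](C)(C)C(C)(C)C)[C@@]1(C)CCCO[Si](C)(C)C(C)(C)C)C1(O)C(=O)CC[C@H](O[Si](C)(C)C(C)(C)C)[C@@]1(C)CCCO[Si](C)(C)C(C)(C)C
F6 | step 19 | bis(phenylselenomethyl) oxepane | O[C@]1(C)CC[C@@H]2OC(C)(C[Se]c3ccccc3)C(O)CC[C@@]2(C)[C@@H]1CC[C@H]1[C@]2(C)CCC(O)C(C)(C[Se]c3ccccc3)O[C@H]2CC[C@]1(C)O
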